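**Retrosynthetic overview**

- The target is reached by hydrogenolysis of its bis(benzyl ether). The bond between the exocyclic CH2 on C4 and the syringyl ring is cut to give a 4-(iodomethyl) lactone and O-benzylated 4-bromo-2,6-dimethoxyphenol (nickel reductive coupling).
- Structural feature: once the syringyl ring is removed, C4 of the lactone (O1–C2(=O)–C3–C4–C5) carries two oxygenated CH2 arms, C5 and the exocyclic CH2. C4 is then a CH(CH2OH)2 carbon that becomes stereogenic only when one arm closes the O1–C2 bond.
- The hydroxymethyl lactone therefore comes from an acetonide-protected bis(hydroxymethyl) α-hydroxy acid. The γ-lactone is the only ring formed in the route, and C3 is the only stereocentre entering that step.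
- The acid comes from a 1,2-diol, made by opening an (S)-2,2-disubstituted epoxy alcohol at its CH2 with a guaiacyl Grignard/copper reagent. The epoxide comes from Sharpless epoxidation of a 2-substituted allylic alcohol.
- The allylic alcohol comes from 2,2-dimethyl-1,3-dioxan-5-one by olefination, hydrogenation, α-methylenation and ester reduction.

Key step: step 9

Remark: the lactone is numbered O1, C2 (carbonyl), C3 (carbinol carbon), C4, C5 throughout; the target is (3S,4S), with the C3 hydroxyl cis to the C4 benzyl group.

**Route**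

Step 1
Reactants: 1 2,2-dimethyl-1,3-dioxan-5-one; 2 triethyl phosphonoacetate
Product: 3 ethyl 2-(2,2-dimethyl-1,3-dioxan-5-ylidene)acetate
Conditions: NaH, THF, 0 °C → rt
Reagents that add atoms: none
Why: Horner–Wadsworth–Emmons olefination of the symmetric ketone by the sodium phosphonate anion should give the exocyclic conjugated ester, and no alkene geometry issue arises because both ring arms are identical.

Step 2
Reactants: 3 ethyl 2-(2,2-dimethyl-1,3-dioxan-5-ylidene)acetate
Product: 4 ethyl 2-(2,2-dimethyl-1,3-dioxan-5-yl)acetate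
Conditions: H2 (1 atm), Pd/C (10 wt%), EtOAc, rt
Reagents that add atoms: none
Why: Heterogeneous catalytic hydrogenation should saturate the conjugated trisubstituted alkene under neutral conditions that leave the acetonide intact, and the new ring CH carries two identical CH2O arms and is not stereogenic.

Step 3
Reactants: 4 ethyl 2-(2,2-dimethyl-1,3-dioxan-5-yl)acetate
Product: 7 ethyl 2-(2,2-dimethyl-1,3-dioxan-5-yl)prop-2-enoate, via Mannich base 5 (not isolated), via ammonium iodide 6 (not isolated)
Conditions: LiN(iPr)2 (LDA), THF, −78 °C; CH2=NMe2+ I−, −78 °C → rt; MeI, MeOH, rt; DBU, CH2Cl2, rt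
Reagents that add atoms: Eschenmoser's salt (N,N-dimethylmethyleneiminium iodide), C=[N+](C)C.[I-]
Why: Eschenmoser methylenation: α-deprotonation of the ester and Mannich addition to the iminium salt give the β-amino ester, exhaustive N-methylation turns the amine into a leaving group, and base-induced β-elimination should give the 2-substituted acrylate.

Step 4
Reactants: 7 ethyl 2-(2,2-dimethyl-1,3-dioxan-5-yl)prop-2-enoate
Product: 8 2-(2,2-dimethyl-1,3-dioxan-5-yl)prop-2-en-1-ol
Conditions: iBu2AlH (DIBAL-H, 2.3 equiv), CH2Cl2, −78 → 0 °C; aq. potassium sodium tartrate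
Reagents that add atoms: none
Why: 1,2-Reduction of the α,β-unsaturated ester by the aluminium hydride at low temperature should give the allylic alcohol without conjugate reduction, and the acetonide is inert to hydride.

Step 5
Reactants: 8 2-(2,2-dimethyl-1,3-dioxan-5-yl)prop-2-en-1-ol
Product: 9 [(2S)-2-(2,2-dimethyl-1,3-dioxan-5-yl)oxiran-2-yl]methanol
Conditions: Ti(OiPr)4 (10 mol%), L-(+)-diisopropyl tartrate (12 mol%), t-BuOOH (2 equiv, decane), 4 Å MS, CH2Cl2, −20 °C
Reagents that add atoms: tert-butyl hydroperoxide, CC(C)(C)OO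
Why: Sharpless asymmetric epoxidation of a 2-substituted allylic alcohol: the titanium tartrate complex with the L-(+)-tartrate should deliver oxygen to the alkene face that gives the S epoxide (the same sense as methallyl alcohol giving (S)-2-methylglycidol), which sets the future C3; catalytic loading with sieves limits opening of the 2,2-disubstituted epoxide.

Step 6
Reactants: 10 4-bromo-2-methoxyphenol
Product: 11 1-(benzyloxy)-4-bromo-2-methoxybenzene
Conditions: BnBr, K2CO3, DMF, rt
Reagents that add atoms: benzyl bromide, BrCc1ccccc1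
Why: Williamson etherification of the phenoxide masks the acidic phenol so that the aryl bromide can be turned into a Grignard reagent.

Step 7
Reactants: 9 [(2S)-2-(2,2-dimethyl-1,3-dioxan-5-yl)oxiran-2-yl]methanol; 11 1-(benzyloxy)-4-bromo-2-methoxybenzene
Product: 13 (2S)-3-(4-benzyloxy-3-methoxyphenyl)-2-(2,2-dimethyl-1,3-dioxan-5-yl)propane-1,2-diol, via aryl Grignard reagent 12 (not isolated)
Conditions: 11 (2.3 equiv), Mg, THF, 50 °C; then CuI (10 mol%), 9, THF, −30 → 0 °C; aq. NH4Cl
Reagents that add atoms: none
Why: Copper-catalysed SN2 opening of the 2,2-disubstituted epoxide by the aryl Grignard reagent should occur at the unsubstituted CH2 (one equivalent of reagent is spent on the free hydroxyl), so the quaternary carbinol centre is untouched and keeps its configuration.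

Step 8
Reactants: 13 (2S)-3-(4-benzyloxy-3-methoxyphenyl)-2-(2,2-dimethyl-1,3-dioxan-5-yl)propane-1,2-diol
Product: 15 (2S)-3-(4-benzyloxy-3-methoxyphenyl)-2-(2,2-dimethyl-1,3-dioxan-5-yl)-2-hydroxypropanoic acid, via hydroxy aldehyde 14 (not isolated)
Conditions: TEMPO (10 mol%), NaOCl (5 mol%), NaClO2 (2 equiv), MeCN/sodium phosphate buffer (pH 6.7), 35 °C; then citric acid to pH 4, extraction
Reagents that add atoms: sodium chlorite, [Na+].[O-]Cl=O
Why: One-pot oxoammonium oxidation of the primary alcohol to the aldehyde followed by Pinnick-type chlorite oxidation to the acid; the tertiary alcohol cannot be oxidised, the buffered medium preserves the acetonide, and the catalytic amount of hypochlorite limits chlorination of the electron-rich ring.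

Step 9
Reactants: 15 (2S)-3-(4-benzyloxy-3-methoxyphenyl)-2-(2,2-dimethyl-1,3-dioxan-5-yl)-2-hydroxypropanoic acid
Product: 18 (3S,4S)-3-(4-benzyloxy-3-methoxybenzyl)-3-hydroxy-4-(hydroxymethyl)oxolan-2-one, via triol acid 16 (not isolated), via C4-epimeric lactone 17 (not isolated)
Conditions: TsOH·H2O (0.2 equiv), THF/H2O (4:1), 60 °C; then toluene, 80 °C, azeotropic removal of water
Reagents that add atoms: none
Why: Aqueous acid hydrolyses the acetonide to triol acid 16, and either diastereotopic hydroxymethyl group then attacks the protonated carboxyl carbon (Fischer lactonisation, 5-exo-trig acyl substitution) to close the O1–C2 bond of the only ring formed in the route. The two γ-lactones 17 and 18 interconvert under the same acid, by reopening to 16 and by direct translactonisation through the free hydroxymethyl group, so the product is chosen by stability and not by the rate of the first closure. The closest known reaction type is the thermodynamically controlled desymmetrising lactonisation of acids that carry a 2-substituted propane-1,3-diol unit. C4 is the new stereocentre and is controlled by the C3 quaternary centre set in step 5: in 18 the C4 hydroxymethyl group is trans to the larger C3 benzyl group and cis to the C3 hydroxyl, which avoids the vicinal cis carbon–carbon interaction present in 17 and allows an O–H···O hydrogen bond in toluene. The step needs selection between the two hydroxymethyl arms; the size difference between benzyl and hydroxyl on C3 and the reversibility of ring closure should secure it, and C3 has no α-hydrogen and cannot epimerise.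

Step 10
Reactants: 18 (3S,4S)-3-(4-benzyloxy-3-methoxybenzyl)-3-hydroxy-4-(hydroxymethyl)oxolan-2-one
Product: 19 (3S,4S)-3-(4-benzyloxy-3-methoxybenzyl)-3-hydroxy-4-(iodomethyl)oxolan-2-one
Conditions: PPh3, I2, imidazole, CH2Cl2, 0 °C → rt
Reagents that add atoms: iodine, II
Why: Appel iodination: the primary alcohol forms an alkoxyphosphonium ion that iodide displaces by SN2 at the CH2, while the hindered tertiary alcohol does not react and C4 is not involved, so the lactone assignment of step 9 is locked.

Step 11
Reactants: 20 4-bromo-2,6-dimethoxyphenol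
Product: 21 2-(benzyloxy)-5-bromo-1,3-dimethoxybenzene
Conditions: BnBr, K2CO3, DMF, 50 °C
Reagents that add atoms: benzyl bromide, BrCc1ccccc1
Why: Williamson etherification of the hindered phenoxide gives an aryl bromide without an acidic proton, protected by the same group as the guaiacyl ring.

Step 12
Reactants: 19 (3S,4S)-3-(4-benzyloxy-3-methoxybenzyl)-3-hydroxy-4-(iodomethyl)oxolan-2-one; 21 2-(benzyloxy)-5-bromo-1,3-dimethoxybenzene
Product: 22 (3S,4S)-3-(4-benzyloxy-3-methoxybenzyl)-4-(4-benzyloxy-3,5-dimethoxybenzyl)-3-hydroxyoxolan-2-one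
Conditions: NiI2 (10 mol%), 4,4'-di-tert-butyl-2,2'-bipyridine (10 mol%), Zn dust (2 equiv), NaI (25 mol%), pyridine (10 mol%), DMPU, 60 °C
Reagents that add atoms: none
Why: Nickel-catalysed reductive cross-electrophile coupling: the aryl bromide adds oxidatively to low-valent nickel, the primary alkyl iodide gives a radical that the arylnickel species captures, and reductive elimination forms the aryl–CH2 bond with Zn as terminal reductant; the lactone and free tertiary alcohol are tolerated and the radical sits on the exocyclic CH2, so C4 is unaffected.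

Step 13
Reactants: 22 (3S,4S)-3-(4-benzyloxy-3-methoxybenzyl)-4-(4-benzyloxy-3,5-dimethoxybenzyl)-3-hydroxyoxolan-2-one
Product: 23 (3S,4S)-3-hydroxy-3-(4-hydroxy-3-methoxybenzyl)-4-(4-hydroxy-3,5-dimethoxybenzyl)oxolan-2-one
Conditions: H2 (1 atm), Pd/C (10 wt%), EtOAc/MeOH, rt
Reagents that add atoms: none
Why: Hydrogenolysis cleaves both benzyl aryl ethers; the tertiary alcohol is homobenzylic and the lactone C–O bonds are not benzylic, so both should survive and both stereocentres are untouched.

**Compound list**

1 | 2,2-dimethyl-1,3-dioxan-5-one | CC1(C)OCC(=O)CO1 | starting material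
2 | triethyl phosphonoacetate | CCOC(=O)CP(=O)(OCC)OCC | starting material
3 | ethyl 2-(2,2-dimethyl-1,3-dioxan-5-ylidene)acetate | CCOC(=O)C=C1COC(C)(C)OC1 | intermediate
4 | ethyl 2-(2,2-dimethyl-1,3-dioxan-5-yl)acetate | CCOC(=O)CC1COC(C)(C)OC1 | intermediate
5 | ethyl 3-(dimethylamino)-2-(2,2-dimethyl-1,3-dioxan-5-yl)propanoate (racemic Mannich base) | CCOC(=O)C(CN(C)C)C1COC(C)(C)OC1 | intermediate
6 | [2-(2,2-dimethyl-1,3-dioxan-5-yl)-3-ethoxy-3-oxopropyl]trimethylammonium iodide (racemic) | CCOC(=O)C(C[N+](C)(C)C)C1COC(C)(C)OC1.[I-] | intermediate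
7 | ethyl 2-(2,2-dimethyl-1,3-dioxan-5-yl)prop-2-enoate | CCOC(=O)C(=C)C1COC(C)(C)OC1 | intermediate
8 | 2-(2,2-dimethyl-1,3-dioxan-5-yl)prop-2-en-1-ol | OCC(=C)C1COC(C)(C)OC1 | intermediate
9 | [(2S)-2-(2,2-dimethyl-1,3-dioxan-5-yl)oxiran-2-yl]methanol | OC[C@]1(CO1)C2COC(C)(C)OC2 | intermediate
10 | 4-bromo-2-methoxyphenol | COc1cc(Br)ccc1O | starting material
11 | 1-(benzyloxy)-4-bromo-2-methoxybenzene | COc1cc(Br)ccc1OCc1ccccc1 | intermediate
12 | (4-benzyloxy-3-methoxyphenyl)magnesium bromide | COc1cc([Mg]Br)ccc1OCc1ccccc1 | intermediate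
13 | (2S)-3-(4-benzyloxy-3-methoxyphenyl)-2-(2,2-dimethyl-1,3-dioxan-5-yl)propane-1,2-diol | OC[C@](O)(Cc1ccc(OCc2ccccc2)c(OC)c1)C1COC(C)(C)OC1 | intermediate
14 | (2S)-3-(4-benzyloxy-3-methoxyphenyl)-2-(2,2-dimethyl-1,3-dioxan-5-yl)-2-hydroxypropanal | O=C[C@](O)(Cc1ccc(OCc2ccccc2)c(OC)c1)C1COC(C)(C)OC1 | intermediate
15 | (2S)-3-(4-benzyloxy-3-methoxyphenyl)-2-(2,2-dimethyl-1,3-dioxan-5-yl)-2-hydroxypropanoic acid | OC(=O)[C@](O)(Cc1ccc(OCc2ccccc2)c(OC)c1)C1COC(C)(C)OC1 | intermediate
16 | (2S)-2-(4-benzyloxy-3-methoxybenzyl)-2,4-dihydroxy-3-(hydroxymethyl)butanoic acid | OC(=O)[C@](O)(Cc1ccc(OCc2ccccc2)c(OC)c1)C(CO)CO | intermediate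
17 | (3S,4R)-3-(4-benzyloxy-3-methoxybenzyl)-3-hydroxy-4-(hydroxymethyl)oxolan-2-one (hydroxymethyl cis to the C3 benzyl group) | COc1cc(C[C@@]2(O)C(=O)OC[C@H]2CO)ccc1OCc1ccccc1 | intermediate
18 | (3S,4S)-3-(4-benzyloxy-3-methoxybenzyl)-3-hydroxy-4-(hydroxymethyl)oxolan-2-one (hydroxymethyl cis to the C3 hydroxyl) | COc1cc(C[C@@]2(O)C(=O)OC[C@@H]2CO)ccc1OCc1ccccc1 | intermediate
19 | (3S,4S)-3-(4-benzyloxy-3-methoxybenzyl)-3-hydroxy-4-(iodomethyl)oxolan-2-one | COc1cc(C[C@@]2(O)C(=O)OC[C@@H]2CI)ccc1OCc1ccccc1 | intermediate
20 | 4-bromo-2,6-dimethoxyphenol | COc1cc(Br)cc(OC)c1O | starting material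
21 | 2-(benzyloxy)-5-bromo-1,3-dimethoxybenzene | COc1cc(Br)cc(OC)c1OCc1ccccc1 | intermediate
22 | (3S,4S)-3-(4-benzyloxy-3-methoxybenzyl)-4-(4-benzyloxy-3,5-dimethoxybenzyl)-3-hydroxyoxolan-2-one | COc1cc(C[C@@]2(O)C(=O)OC[C@@H]2Cc2cc(OC)c(OCc3ccccc3)c(OC)c2)ccc1OCc1ccccc1 | intermediate
23 | (3S,4S)-3-hydroxy-3-(4-hydroxy-3-methoxybenzyl)-4-(4-hydroxy-3,5-dimethoxybenzyl)oxolan-2-one | COc1cc(C[C@@]2(O)C(=O)OC[C@@H]2Cc2cc(OC)c(O)c(OC)c2)ccc1O | target

**Step count**

Total: 13 steps. Longest linear sequence: 11 steps (steps 1–5, 7–10, 12, 13); steps 6 and 11 are single-step side branches.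

**Steps most likely to fail**

1. Step 9. The equilibrium between closure through one hydroxymethyl arm and closure through the other may not lie far enough to one side, or equilibration may be slow, so group selection at C4 would be incomplete. Separated 17 can in any case be returned to the same conditions. The fallback replaces unassisted equilibrium by covalent trapping. It sets out from the mixture of 17 and 18 obtained in step 9. The mixture is heated with phenylboronic acid and catalytic TsOH·H2O in toluene with azeotropic removal of water. Only 18 has the C3 hydroxyl and the C4 hydroxymethyl group cis, so only it can close the six-membered cyclic phenylboronate of 18 F1, and continuing translactonisation should drain 17 into F1. Transesterification of F1 with pinacol in THF at rt, under neutral conditions where the lactones no longer interconvert, returns the route at 18.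

2. Step 12. Oxidative addition of the electron-rich aryl bromide may be slow relative to radical formation from the alkyl iodide, so reduction or dimerisation of the iodide would compete with cross-coupling. The fallback separates the two events in a Negishi coupling. It sets out from 19. Zinc insertion (I2-activated Zn dust, DMF, rt) gives the alkylzinc iodide of the lactone F2. F2 is then coupled with 21 under palladium catalysis (Pd2(dba)3, 2-dicyclohexylphosphino-2',6'-dimethoxybiphenyl, DMF, 50 °C) and comes back to the route at 22.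

3. Step 8. Over-oxidation with C–C cleavage at the α-hydroxy aldehyde or acid stage, or electrophilic chlorination of the benzyloxy-methoxy ring, may erode the material. The fallback moves the oxidation ahead of the arylation, so the arene never meets an oxidant. It sets out from 9. Oxidation with catalytic RuCl3 hydrate and NaIO4 (MeCN/EtOAc/H2O) gives (2R)-2-(2,2-dimethyl-1,3-dioxan-5-yl)oxirane-2-carboxylic acid F3. Esterification with MeI and K2CO3 in DMF gives methyl (2R)-2-(2,2-dimethyl-1,3-dioxan-5-yl)oxirane-2-carboxylate F4. CuI-catalysed opening of F4 at the epoxide CH2 with Grignard reagent 12 (THF, −40 °C) gives methyl (2S)-3-(4-benzyloxy-3-methoxyphenyl)-2-(2,2-dimethyl-1,3-dioxan-5-yl)-2-hydroxypropanoate F5. F5 is submitted to the conditions of step 9, where acetonide hydrolysis and lactonising transesterification bring it back to the route at 18.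

**Further compounds**

F1 | step 9 | cyclic phenylboronate of 18 (boron bridging the C3 oxygen and the C4 CH2O oxygen, cis-fused 1,3,2-dioxaborinane) | COc1cc(C[C@@]2(OB(c3ccccc3)OC4)C(=O)OC[C@@H]24)ccc1OCc1ccccc1
F2 | step 12 | {[(3S,4S)-4-(4-benzyloxy-3-methoxybenzyl)-4-hydroxy-5-oxooxolan-3-yl]methyl}zinc iodide | COc1cc(C[C@@]2(O)C(=O)OC[C@@H]2C[Zn]I)ccc1OCc1ccccc1
F3 | step 8 | (2R)-2-(2,2-dimethyl-1,3-dioxan-5-yl)oxirane-2-carboxylic acid | OC(=O)[C@]1(CO1)C2COC(C)(C)OC2
F4 | step 8 | methyl (2R)-2-(2,2-dimethyl-1,3-dioxan-5-yl)oxirane-2-carboxylate | COC(=O)[C@]1(CO1)C2COC(C)(C)OC2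
F5 | step 8 | methyl (2S)-3-(4-benzyloxy-3-methoxyphenyl)-2-(2,2-dimethyl-1,3-dioxan-5-yl)-2-hydroxypropanoate | COC(=O)[C@](O)(Cc1ccc(OCc2ccccc2)c(OC)c1)C1COC(C)(C)OC1
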